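The oxygen-bridged ring A (a 7-oxabicyclo[2.2.1]heptane: O spanning C1 and C4, carbons C1–C5 and C10) is read as the [3+2] adduct of an aldehyde C1=O and a three-carbon C2–C3–C4 unit. A ring B cyclohexanone carrying, trans to one another, a formyl group on quaternary C10 and a 1-methyl-2,2-bis(methoxycarbonyl)cyclopropyl group on C5 undergoes a Sc(OTf)3-catalysed intramolecular cycloaddition. It forms C1–C2 and O–C4 in one operation, closing ring A with its ether bridge and setting C1 and C4. The activating malonate on C2 is then excised, and ring B is completed by allylic alkylation, olefination, angeloylation and an epoxide-triggered lactonisation.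

Key step: step 8

Remark (naming): locants C1–C15 follow eudesmane numbering of the target (ring A = C1–C5, C10; ring B = C5–C10; C11–C13 side chain on C7; C14 on C10; C15 on C4); α/β refer to the usual drawing with C14 β; TBS = tert-butyldimethylsilyl.

Assumption: the lithium amide of (R,R)-bis(1-phenylethyl)amine is taken to deliver the (S)-enol silane, by analogy with its behaviour toward 4-tert-butylcyclohexanone; if the sense is opposite, the (S,S)-amide is used.

Step 1
Reactants: 1 4-[(tert-butyldimethylsilyl)oxy]cyclohexan-1-one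
Product: 3 (S)-4-[(tert-butyldimethylsilyl)oxy]cyclohex-2-en-1-one, via enol silane 2 (not isolated)
Conditions: (R,R)-bis(1-phenylethyl)amine, n-BuLi, Me3SiCl, THF, −100 to −78 °C; then Pd(OAc)2 (10 mol %), O2 (1 atm), DMSO, 25 °C
Reagents that add atoms: none
Why: Enantiotopic α-deprotonation of the prochiral ketone by the C2-symmetric chiral lithium amide with in situ silylation should set the C6 stereocentre (desymmetrisation), and Saegusa–Ito oxidation of the enol silane then gives the enone.

Step 2
Reactants: 3 (S)-4-[(tert-butyldimethylsilyl)oxy]cyclohex-2-en-1-one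
Product: 4 (S)-4-[(tert-butyldimethylsilyl)oxy]-2-iodocyclohex-2-en-1-one
Conditions: I2, pyridine, CH2Cl2, 0 to 25 °C
Reagents that add atoms: iodine (II)
Why: Pyridine-mediated α-iodination of the enone (conjugate addition, iodination, elimination) installs a coupling handle at the future C10 without touching the C6 stereocentre.

Step 3
Reactants: 4 (S)-4-[(tert-butyldimethylsilyl)oxy]-2-iodocyclohex-2-en-1-one; 5 tetramethylstannane
Product: 6 (S)-4-[(tert-butyldimethylsilyl)oxy]-2-methylcyclohex-2-en-1-one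
Conditions: 5, Pd2(dba)3 (2.5 mol %), AsPh3, CuI (10 mol %), NMP, 60 °C
Reagents that add atoms: tetramethylstannane (C[Sn](C)(C)C)
Why: Stille coupling of the α-iodoenone transfers the methyl group (C14) under neutral conditions that leave the γ-silyloxy enone intact.

Step 4
Reactants: 6 (S)-4-[(tert-butyldimethylsilyl)oxy]-2-methylcyclohex-2-en-1-one; 7 isopropenylmagnesium bromide; 8 benzyl chloromethyl ether
Product: 10 (2R,3S,4S)-2-[(benzyloxy)methyl]-4-[(tert-butyldimethylsilyl)oxy]-2-methyl-3-(prop-1-en-2-yl)cyclohexan-1-one, via magnesium enolate 9 (not isolated)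
Conditions: 7, CuBr·SMe2 (20 mol %), THF, −78 to −40 °C; then 8, DMPU, −40 to 0 °C
Reagents that add atoms: isopropenylmagnesium bromide (C=C(C)[Mg]Br); benzyl chloromethyl ether (ClCOCc1ccccc1)
Why: Copper-catalysed 1,4-addition should occur anti to the adjacent C6 silyloxy group (sets C5), and C-alkylation of the tetrasubstituted enolate by the reactive chloromethyl ether should occur anti to the new isopropenyl group (sets quaternary C10), a three-component conjugate addition–enolate alkylation.

Step 5
Reactants: 10 (2R,3S,4S)-2-[(benzyloxy)methyl]-4-[(tert-butyldimethylsilyl)oxy]-2-methyl-3-(prop-1-en-2-yl)cyclohexan-1-one; 11 dimethyl 2-diazomalonate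
Product: 12 dimethyl 2-{(1S,2R,6S)-2-[(benzyloxy)methyl]-6-[(tert-butyldimethylsilyl)oxy]-2-methyl-3-oxocyclohexyl}-2-methylcyclopropane-1,1-dicarboxylate (both epimers at the cyclopropane carbon C4)
Conditions: 11 (slow addition), Rh2(esp)2 (1 mol %), CH2Cl2, 40 °C
Reagents that add atoms: dimethyl 2-diazomalonate (COC(=O)C(=[N+]=[N-])C(=O)OC)
Why: Rhodium-carbenoid cyclopropanation of the only alkene, an electron-rich 1,1-disubstituted one with an exposed CH2 terminus, gives the donor–acceptor cyclopropane; the new centre C4 is uncontrolled and need not be controlled.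

Step 6
Reactants: 12 benzyl ether cyclopropane diester
Product: 13 dimethyl 2-{(1S,2R,6S)-6-[(tert-butyldimethylsilyl)oxy]-2-(hydroxymethyl)-2-methyl-3-oxocyclohexyl}-2-methylcyclopropane-1,1-dicarboxylate
Conditions: H2 (1 atm), palladium on carbon (Pd/C, 10 %), EtOAc, 25 °C
Reagents that add atoms: none
Why: Hydrogenolysis of the benzyl ether; no alkene remains, and alkyl-substituted cyclopropane-1,1-diesters, the ketone and the silyl ether are inert under these conditions.

Step 7
Reactants: 13 hydroxymethyl cyclopropane diester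
Product: 14 dimethyl 2-{(1S,2R,6S)-6-[(tert-butyldimethylsilyl)oxy]-2-formyl-2-methyl-3-oxocyclohexyl}-2-methylcyclopropane-1,1-dicarboxylate
Conditions: Dess–Martin periodinane, NaHCO3, CH2Cl2, 25 °C
Reagents that add atoms: none
Why: Dess–Martin oxidation of the neopentyl primary alcohol gives the non-enolisable aldehyde (C1) under neutral conditions that avoid retro-Claisen deformylation of the β-keto aldehyde.

Step 8
Reactants: 14 formyl cyclopropane diester
Product: 15 dimethyl 6α-[(tert-butyldimethylsilyl)oxy]-1β,4β-epoxy-9-oxo-11,12,13-trinoreudesmane-2,2-dicarboxylate (5α-H, 10β-methyl)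
Conditions: Sc(OTf)3 (20 mol %), 4 Å molecular sieves, ClCH2CH2Cl, 25 to 60 °C
Reagents that add atoms: none
Why: Sc(OTf)3 chelates the geminal diester and heterolyses the C2–C4 cyclopropane bond toward the tertiary carbon C4, the formyl oxygen captures C4 to give a five-membered cyclic oxocarbenium ion, and the scandium malonate at C2 adds to C1; this is the Lewis-acid intramolecular [3+2] cross-cycloaddition of 2-tethered cyclopropane-1,1-diesters with carbonyl groups, a known entry to oxa-bridged bicyclo[n.2.1] skeletons. The O–C4 closure is 5-exo-tet on the breaking cyclopropane bond, and the C1–C2 closure is 6-exo-trig along the new carbocycle (5-endo with respect to the oxolane, as in every cycloaddition of this class). C1 and C4 arise together as bridgeheads and are necessarily cis-bridged, so only the face of bridging is at issue: SN1-like, reversible C4–O bonding erases the cyclopropane configuration (both epimers of 14 converge), and the malonate arm should close on the ring face that carries H-5 and C9 rather than the face carrying the C10 methyl and the silyloxy-bearing C6, which places C14 exo and gives the 1β,4β-bridge. The step needs aldehyde-over-ketone chemoselectivity, secured by the higher electrophilicity of the aldehyde and by geometry, since the formyl and cyclopropyl groups are trans-diequatorial and gauche whereas the ring ketone C9 is antiperiplanar to C4. It also needs ring closure to outrun proton loss from the C4 cation, which the intramolecular oxygen trap favours.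

Step 9
Reactants: 15 tricyclic keto diester
Product: 16 6α-[(tert-butyldimethylsilyl)oxy]-1β,4β-epoxy-9-oxo-11,12,13-trinoreudesmane-2,2-dicarboxylic acid
Conditions: LiOH·H2O, THF/MeOH/H2O, 60 °C; then 1 M HCl, 0 °C
Reagents that add atoms: lithium hydroxide ([Li+].[OH-])
Why: Saponification of both methyl esters; C2 is quaternary and the β-positions carry only the bridgehead ether, so no elimination or retro-aldol pathway is open.

Step 10
Reactants: 16 malonic diacid
Product: 17 6α-[(tert-butyldimethylsilyl)oxy]-1β,4β-epoxy-11,12,13-trinoreudesman-9-one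
Conditions: 9-mesityl-10-phenylacridinium tetrafluoroborate (5 mol %), (PhS)2 (10 mol %), i-Pr2NEt, CF3CH2OH, 450 nm LEDs, 25 °C
Reagents that add atoms: none
Why: Organophotoredox double hydrodecarboxylation of the malonic acid (carboxylate oxidation, loss of CO2, hydrogen-atom transfer from thiophenol, twice) should replace both carboxyl groups by hydrogen, with β-scission of the C2 radical blocked because C1 is a bridgehead.

Step 11
Reactants: 17 tricyclic ketone
Product: 18 6α-[(tert-butyldimethylsilyl)oxy]-1β,4β-epoxy-11,12,13-trinoreudesm-7-en-9-one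
Conditions: 2-iodoxybenzoic acid (IBX), 4-methoxypyridine N-oxide, DMSO, 25 to 40 °C
Reagents that add atoms: none
Why: IBX dehydrogenation of the ketone; C10 is quaternary, so enolisation and desaturation can only occur toward C8–C7.

Step 12
Reactants: 18 enone
Product: 19 6α-[(tert-butyldimethylsilyl)oxy]-1β,4β-epoxy-11,12,13-trinoreudesm-7-en-9β-ol
Conditions: NaBH4, CeCl3·7H2O, MeOH, −78 to 0 °C
Reagents that add atoms: none
Why: Luche 1,2-reduction; hydride should reach C9 from the α-face, opposite the axial C10 methyl, giving the 9β (equatorial) allylic alcohol.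

Step 13
Reactants: 19 allylic alcohol
Product: 20 methyl 6α-[(tert-butyldimethylsilyl)oxy]-1β,4β-epoxy-11,12,13-trinoreudesm-7-en-9β-yl carbonate
Conditions: ClCO2Me, pyridine, DMAP (cat.), CH2Cl2, 0 to 25 °C
Reagents that add atoms: methyl chloroformate (COC(=O)Cl)
Why: Acylation of the hindered secondary allylic alcohol with the small chloroformate gives the allylic carbonate needed for ionisation.

Step 14
Reactants: 20 allylic carbonate; 21 tert-butyl 2-(diethoxyphosphoryl)acetate
Product: 22 tert-butyl 2-(diethoxyphosphoryl)-2-{6α-[(tert-butyldimethylsilyl)oxy]-1β,4β-epoxy-11,12,13-trinoreudesm-8-en-7β-yl}acetate (epimers at C11)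
Conditions: 21, Pd2(dba)3 (2.5 mol %), PPh3 (10 mol %), THF, 65 °C
Reagents that add atoms: tert-butyl 2-(diethoxyphosphoryl)acetate (CCOP(=O)(OCC)CC(=O)OC(C)(C)C)
Why: Tsuji–Trost allylic alkylation: zerovalent palladium ionises the 9β-carbonate with inversion (metal on the α-face), and the phosphonoacetate carbanion, generated by the liberated methoxide, attacks anti to the metal at C7, the allyl terminus remote from quaternary C10 and not shielded by the β-methyl, so the C7–C11 bond forms on the β-face (net retention) and the double bond moves to C8–C9.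

Step 15
Reactants: 22 allylated phosphonoacetate
Product: 23 tert-butyl 6α-[(tert-butyldimethylsilyl)oxy]-1β,4β-epoxyeudesma-8,11(13)-dien-12-oate (7α-H)
Conditions: aqueous CH2O (37 %), K2CO3, THF, 25 to 50 °C
Reagents that add atoms: formaldehyde (C=O)
Why: Horner–Wadsworth–Emmons methylenation of the α-substituted phosphonoacetate with formaldehyde gives the 2-substituted acrylate (C11=C13) and removes the C11 stereocentre.

Step 16
Reactants: 23 silyl ether acrylate
Product: 24 tert-butyl 1β,4β-epoxy-6α-hydroxyeudesma-8,11(13)-dien-12-oate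
Conditions: HF·pyridine, pyridine, THF, 0 to 25 °C
Reagents that add atoms: none
Why: Fluoride-mediated desilylation under mildly acidic, non-basic conditions frees the C6 hydroxyl without alkoxide-driven conjugate addition or lactonisation onto the acrylate.

Step 17
Reactants: 24 C6 alcohol; 25 angelic acid ((Z)-2-methylbut-2-enoic acid)
Product: 26 tert-butyl 6α-(angeloyloxy)-1β,4β-epoxyeudesma-8,11(13)-dien-12-oate
Conditions: 25, 2,4,6-trichlorobenzoyl chloride, Et3N, toluene, 25 °C; then 24, 80 °C
Reagents that add atoms: angelic acid (C/C=C(/C)C(=O)O)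
Why: Yamaguchi-type esterification through the 2,4,6-trichlorobenzoyl mixed anhydride, run without a nucleophilic catalyst, acylates the only free hydroxyl and should preserve the (Z)-geometry of the angeloyl group.

Step 18
Reactants: 26 angelate diene ester
Product: 28 6α-(angeloyloxy)-1β,4β-epoxy-9α-hydroxyeudesm-11(13)-en-12,8β-olide (CNP0328162.1), via epoxide 27 (not isolated)
Conditions: mCPBA, CH2Cl2, 0 to 25 °C; then CF3CO2H (2 equiv), 0 °C
Reagents that add atoms: mCPBA (O=C(OO)c1cccc(Cl)c1)
Why: Prilezhaev epoxidation of the only electron-rich alkene on the α-face (anti to the axial C10 methyl), then acid-promoted 5-exo opening of the epoxide at C8 by the β-disposed ester carbonyl with inversion and loss of isobutene: trans-diaxial (Fürst–Plattner) opening sets 8β-O and 9α-OH and closes the cis-fused α-methylene lactone.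

Compound list
1 | 4-[(tert-butyldimethylsilyl)oxy]cyclohexan-1-one | O=C1CCC(O[Si](C)(C)C(C)(C)C)CC1 | starting material
2 | (S)-tert-butyldimethyl{[4-(trimethylsilyloxy)cyclohex-3-en-1-yl]oxy}silane | C[Si](C)(C)OC1=CC[C@@H](O[Si](C)(C)C(C)(C)C)CC1 | intermediate (not isolated)
3 | (S)-4-[(tert-butyldimethylsilyl)oxy]cyclohex-2-en-1-one | O=C1C=C[C@@H](O[Si](C)(C)C(C)(C)C)CC1 | intermediate
4 | (S)-4-[(tert-butyldimethylsilyl)oxy]-2-iodocyclohex-2-en-1-one | O=C1C(I)=C[C@@H](O[Si](C)(C)C(C)(C)C)CC1 | intermediate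
5 | tetramethylstannane | C[Sn](C)(C)C | starting material
6 | (S)-4-[(tert-butyldimethylsilyl)oxy]-2-methylcyclohex-2-en-1-one | CC1=C[C@@H](O[Si](C)(C)C(C)(C)C)CCC1=O | intermediate
7 | isopropenylmagnesium bromide | C=C(C)[Mg]Br | starting material
8 | benzyl chloromethyl ether | ClCOCc1ccccc1 | starting material
9 | bromomagnesium enolate of (3S,4S)-4-[(tert-butyldimethylsilyl)oxy]-2-methyl-3-(prop-1-en-2-yl)cyclohexan-1-one | CC1=C(O[Mg]Br)CC[C@H](O[Si](C)(C)C(C)(C)C)[C@H]1C(C)=C | intermediate (not isolated)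
10 | (2R,3S,4S)-2-[(benzyloxy)methyl]-4-[(tert-butyldimethylsilyl)oxy]-2-methyl-3-(prop-1-en-2-yl)cyclohexan-1-one | O=C1CC[C@H](O[Si](C)(C)C(C)(C)C)[C@@H](C(C)=C)[C@]1(C)COCc1ccccc1 | intermediate
11 | dimethyl 2-diazomalonate | COC(=O)C(=[N+]=[N-])C(=O)OC | starting material
12 | dimethyl 2-{(1S,2R,6S)-2-[(benzyloxy)methyl]-6-[(tert-butyldimethylsilyl)oxy]-2-methyl-3-oxocyclohexyl}-2-methylcyclopropane-1,1-dicarboxylate (C4 epimers) | O=C1CC[C@H](O[Si](C)(C)C(C)(C)C)[C@@H](C2(C)CC2(C(=O)OC)C(=O)OC)[C@]1(C)COCc1ccccc1 | intermediate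
13 | dimethyl 2-{(1S,2R,6S)-6-[(tert-butyldimethylsilyl)oxy]-2-(hydroxymethyl)-2-methyl-3-oxocyclohexyl}-2-methylcyclopropane-1,1-dicarboxylate | O=C1CC[C@H](O[Si](C)(C)C(C)(C)C)[C@@H](C2(C)CC2(C(=O)OC)C(=O)OC)[C@]1(C)CO | intermediate
14 | dimethyl 2-{(1S,2R,6S)-6-[(tert-butyldimethylsilyl)oxy]-2-formyl-2-methyl-3-oxocyclohexyl}-2-methylcyclopropane-1,1-dicarboxylate | O=C1CC[C@H](O[Si](C)(C)C(C)(C)C)[C@@H](C2(C)CC2(C(=O)OC)C(=O)OC)[C@]1(C)C=O | intermediate
15 | dimethyl 6α-[(tert-butyldimethylsilyl)oxy]-1β,4β-epoxy-9-oxo-11,12,13-trinoreudesmane-2,2-dicarboxylate | O=C1CC[C@H](O[Si](C)(C)C(C)(C)C)[C@@H]2[C@]1(C)[C@H]1C(C(=O)OC)(C(=O)OC)C[C@]2(C)O1 | intermediate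
16 | 6α-[(tert-butyldimethylsilyl)oxy]-1β,4β-epoxy-9-oxo-11,12,13-trinoreudesmane-2,2-dicarboxylic acid | O=C1CC[C@H](O[Si](C)(C)C(C)(C)C)[C@@H]2[C@]1(C)[C@H]1C(C(=O)O)(C(=O)O)C[C@]2(C)O1 | intermediate
17 | 6α-[(tert-butyldimethylsilyl)oxy]-1β,4β-epoxy-11,12,13-trinoreudesman-9-one | O=C1CC[C@H](O[Si](C)(C)C(C)(C)C)[C@@H]2[C@]1(C)[C@H]1CC[C@]2(C)O1 | intermediate
18 | 6α-[(tert-butyldimethylsilyl)oxy]-1β,4β-epoxy-11,12,13-trinoreudesm-7-en-9-one | O=C1C=C[C@H](O[Si](C)(C)C(C)(C)C)[C@@H]2[C@]1(C)[C@H]1CC[C@]2(C)O1 | intermediate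
19 | 6α-[(tert-butyldimethylsilyl)oxy]-1β,4β-epoxy-11,12,13-trinoreudesm-7-en-9β-ol | O[C@H]1C=C[C@H](O[Si](C)(C)C(C)(C)C)[C@@H]2[C@]1(C)[C@H]1CC[C@]2(C)O1 | intermediate
20 | methyl 6α-[(tert-butyldimethylsilyl)oxy]-1β,4β-epoxy-11,12,13-trinoreudesm-7-en-9β-yl carbonate | COC(=O)O[C@H]1C=C[C@H](O[Si](C)(C)C(C)(C)C)[C@@H]2[C@]1(C)[C@H]1CC[C@]2(C)O1 | intermediate
21 | tert-butyl 2-(diethoxyphosphoryl)acetate | CCOP(=O)(OCC)CC(=O)OC(C)(C)C | starting material
22 | tert-butyl 2-(diethoxyphosphoryl)-2-{6α-[(tert-butyldimethylsilyl)oxy]-1β,4β-epoxy-11,12,13-trinoreudesm-8-en-7β-yl}acetate (C11 epimers) | C1=C[C@@H](C(P(=O)(OCC)OCC)C(=O)OC(C)(C)C)[C@H](O[Si](C)(C)C(C)(C)C)[C@@H]2[C@]1(C)[C@H]1CC[C@]2(C)O1 | intermediate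
23 | tert-butyl 6α-[(tert-butyldimethylsilyl)oxy]-1β,4β-epoxyeudesma-8,11(13)-dien-12-oate | C1=C[C@@H](C(=C)C(=O)OC(C)(C)C)[C@H](O[Si](C)(C)C(C)(C)C)[C@@H]2[C@]1(C)[C@H]1CC[C@]2(C)O1 | intermediate
24 | tert-butyl 1β,4β-epoxy-6α-hydroxyeudesma-8,11(13)-dien-12-oate | C1=C[C@@H](C(=C)C(=O)OC(C)(C)C)[C@H](O)[C@@H]2[C@]1(C)[C@H]1CC[C@]2(C)O1 | intermediate
25 | angelic acid, (Z)-2-methylbut-2-enoic acid | C/C=C(/C)C(=O)O | starting material
26 | tert-butyl 6α-(angeloyloxy)-1β,4β-epoxyeudesma-8,11(13)-dien-12-oate | C1=C[C@@H](C(=C)C(=O)OC(C)(C)C)[C@H](OC(=O)/C(C)=C\C)[C@@H]2[C@]1(C)[C@H]1CC[C@]2(C)O1 | intermediate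
27 | tert-butyl 6α-(angeloyloxy)-1β,4β:8α,9α-diepoxyeudesm-11(13)-en-12-oate | O1[C@@H]2[C@H]1[C@@H](C(=C)C(=O)OC(C)(C)C)[C@H](OC(=O)/C(C)=C\C)[C@@H]3[C@]2(C)[C@H]2CC[C@]3(C)O2 | intermediate (not isolated)
28 | 6α-(angeloyloxy)-1β,4β-epoxy-9α-hydroxyeudesm-11(13)-en-12,8β-olide (CNP0328162.1) | C=C1C(=O)O[C@H]2[C@@H]1[C@H](OC(=O)/C(C)=C\C)[C@@H]1[C@@](C)([C@@H]2O)[C@H]2CC[C@]1(C)O2 | target

Total step count: 18
Longest linear sequence: 18 steps (from 1 to 28; all other components are commercial reagents)

Steps most likely to fail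

Step 8 (key cycloaddition). What may go wrong: bridging on the wrong ring face (C14 endo), proton loss from the C4 cation before the oxygen trap, or participation of the ring ketone instead of the aldehyde. Fallback, setting out from 6 and coming back at 17: the copper-catalysed isopropenyl addition to 6 is quenched with gaseous formaldehyde to give the hydroxymethyl ketone F1. Dess–Martin oxidation gives the keto aldehyde F2. Reagent-controlled, aldehyde-selective Brown allylboration ((+)-Ipc2B(allyl), chosen to deliver the (R)-carbinol) gives the homoallylic alcohol F3. Ring-closing metathesis with the second-generation Grubbs catalyst closes ring A as the cyclohexenol F4 (C3=C4). Markovnikov transannular hydroalkoxylation (Co(salen) catalyst, N-fluoro-2,4,6-trimethylpyridinium triflate, PhSiH3; or catalytic TfOH) then joins the 1β-oxygen to C4 and gives 17, bypassing steps 5–10 and forming the two bonds in separate operations.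

Step 5 (cyclopropanation). What may go wrong: steric retardation at the flanked isopropenyl group, with the carbenoid diverted into carbonyl-ylide or ether-ylide and C–H insertion pathways. Fallback, setting out from 10 and coming back at 12: photocatalytic Kharasch-type atom-transfer radical addition of dimethyl bromomalonate (Ru(bpy)3Cl2, LiBr, blue light) puts the malonyl radical on the CH2 terminus and bromine on the tertiary carbon, giving the γ-bromo malonate F5. DBU-mediated 3-exo-tet ring closure with loss of hydrogen bromide then gives 12 without any metal carbenoid.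

Step 14 (allylic alkylation). What may go wrong: slow ionisation of the pseudo-equatorial carbonate, β-hydride elimination of the allyl complex to a ring B diene, or attack at the wrong allyl terminus. Fallback, setting out from 18 and coming back at 23: Michael addition of 21 to enone 18 under equilibrating conditions (catalytic Cs2CO3, THF) should place the side chain equatorial (β) on C7 and give the keto phosphonate F6. Horner–Wadsworth–Emmons methylenation (aqueous CH2O, K2CO3) gives the keto acrylate F7. Tf2O with 2,6-di-tert-butyl-4-methylpyridine gives the enol triflate F8 (only C8 is enolisable). Palladium-catalysed formate reduction (Pd(OAc)2, PPh3, HCO2H, Bu3N, DMF) then gives 23.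

Further compounds
F1 | step 8 | (2R,3S,4S)-4-[(tert-butyldimethylsilyl)oxy]-2-(hydroxymethyl)-2-methyl-3-(prop-1-en-2-yl)cyclohexan-1-one | O=C1CC[C@H](O[Si](C)(C)C(C)(C)C)[C@@H](C(C)=C)[C@]1(C)CO
F2 | step 8 | (1R,2S,3S)-3-[(tert-butyldimethylsilyl)oxy]-1-methyl-6-oxo-2-(prop-1-en-2-yl)cyclohexane-1-carbaldehyde | O=C1CC[C@H](O[Si](C)(C)C(C)(C)C)[C@@H](C(C)=C)[C@]1(C)C=O
F3 | step 8 | (2R,3S,4S)-4-[(tert-butyldimethylsilyl)oxy]-2-[(R)-1-hydroxybut-3-en-1-yl]-2-methyl-3-(prop-1-en-2-yl)cyclohexan-1-one | O=C1CC[C@H](O[Si](C)(C)C(C)(C)C)[C@@H](C(C)=C)[C@]1(C)[C@H](O)CC=C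
F4 | step 8 | 6α-[(tert-butyldimethylsilyl)oxy]-1β-hydroxy-11,12,13-trinoreudesm-3-en-9-one | O=C1CC[C@H](O[Si](C)(C)C(C)(C)C)[C@@H]2[C@]1(C)[C@H](O)CC=C2C
F5 | step 5 | dimethyl 2-{2-bromo-2-[(1S,2R,6S)-2-[(benzyloxy)methyl]-6-[(tert-butyldimethylsilyl)oxy]-2-methyl-3-oxocyclohexyl]propyl}malonate | O=C1CC[C@H](O[Si](C)(C)C(C)(C)C)[C@@H](C(C)(Br)CC(C(=O)OC)C(=O)OC)[C@]1(C)COCc1ccccc1
F6 | step 14 | tert-butyl 2-(diethoxyphosphoryl)-2-{6α-[(tert-butyldimethylsilyl)oxy]-1β,4β-epoxy-9-oxo-11,12,13-trinoreudesman-7β-yl}acetate | O=C1C[C@@H](C(P(=O)(OCC)OCC)C(=O)OC(C)(C)C)[C@H](O[Si](C)(C)C(C)(C)C)[C@@H]2[C@]1(C)[C@H]1CC[C@]2(C)O1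
F7 | step 14 | tert-butyl 6α-[(tert-butyldimethylsilyl)oxy]-1β,4β-epoxy-9-oxoeudesm-11(13)-en-12-oate | O=C1C[C@@H](C(=C)C(=O)OC(C)(C)C)[C@H](O[Si](C)(C)C(C)(C)C)[C@@H]2[C@]1(C)[C@H]1CC[C@]2(C)O1
F8 | step 14 | tert-butyl 6α-[(tert-butyldimethylsilyl)oxy]-1β,4β-epoxy-9-[(trifluoromethylsulfonyl)oxy]eudesma-8,11(13)-dien-12-oate | O=S(=O)(OC1=C[C@@H](C(=C)C(=O)OC(C)(C)C)[C@H](O[Si](C)(C)C(C)(C)C)[C@@H]2[C@]1(C)[C@H]1CC[C@]2(C)O1)C(F)(F)F
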